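## Retrosynthetic overview

1. C2–C4 and the C3 stereocentre ⇐ dimethyl 2,3-O-isopropylidene-D-tartrate 1 (→ mono-acid 2 → ketone 3 in the flask → hydroxy acid 4); the second tartrate carboxyl is a traceless handle on C4.
2. O1–C8a aryl ether ⇐ SNAr: bought phenol 5, as its MOM ether 6, takes the tertiary alkoxide of 4 to give aryl-ether acid 7.
3. C4–C4a (key bond, pyran ring) ⇐ light-driven nickel/photoredox ring-closing decarboxylative arylation of 7 to the cis-fused tricycle 8; C4 is re-set from C3.
4. Enone C=C ⇐ Claisen–Schmidt of aldehyde 8 with 2,4-dihydroxyacetophenone 9 (aldol 10 → chalcone 11); acid unmasking gives target 12.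
5. Ring order: both benzene rings and the dioxolane are bought; the pyran ring is the only ring made (line 3); the dioxolane is opened last.

The target is the cis-diol, (3S,4S), with an E enone. Chroman numbering (O1, C2, C3, C4, C4a … C8a) is used throughout.

Assumption: 5 (3-bromo-4-fluoro-5-hydroxybenzaldehyde) is taken as a purchasable catalogue building block, like 1 and 9.

## Route

Step 1
Reactants: 1 dimethyl (4S,5S)-2,2-dimethyl-1,3-dioxolane-4,5-dicarboxylate (dimethyl 2,3-O-isopropylidene-D-tartrate)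
Product: 2 (4S,5S)-5-(methoxycarbonyl)-2,2-dimethyl-1,3-dioxolane-4-carboxylic acid
Conditions: KOH (1.0 equiv), MeOH, 0 °C → rt, 3 h; then 1 M HCl (0 °C) to pH 3
Reagents that add atoms: potassium hydroxide, [K+].[OH-]
Why: Mono-saponification of a C2-symmetric diester (ester hydrolysis), self-limiting because the first carboxylate deactivates the second ester toward hydroxide; neither stereocentre is touched.

Step 2
Reactants: 2 (4S,5S)-5-(methoxycarbonyl)-2,2-dimethyl-1,3-dioxolane-4-carboxylic acid
Product: 4 (4S,5S)-5-(2-hydroxypropan-2-yl)-2,2-dimethyl-1,3-dioxolane-4-carboxylic acid, via methyl ketone carboxylate 3 (not isolated)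
Conditions: MeMgBr (3.5 equiv), THF, −20 °C → rt; then 1 M HCl (0 °C) to pH 3
Reagents that add atoms: methylmagnesium bromide, C[Mg]Br
Why: Double Grignard addition to the ester while the magnesium carboxylate stays inert; no bond to the future C3 is broken and the trans-acetonide is the thermodynamic arrangement, so the bought (S) centre is kept, and the trans ring fusion that a lactone would need prevents lactonisation.

Step 3
Reactants: 5 3-bromo-4-fluoro-5-hydroxybenzaldehyde
Product: 6 3-bromo-4-fluoro-5-(methoxymethoxy)benzaldehyde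
Conditions: MOMCl (1.3 equiv), K2CO3 (2 equiv), DMF, 0 °C → rt
Reagents that add atoms: chloromethyl methyl ether, COCCl
Why: Williamson-type O-alkylation of an acidic phenol (MOM protection), which removes the phenoxide that would otherwise shut down SNAr at the neighbouring C–F.

Step 4
Reactants: 4 (4S,5S)-5-(2-hydroxypropan-2-yl)-2,2-dimethyl-1,3-dioxolane-4-carboxylic acid; 6 3-bromo-4-fluoro-5-(methoxymethoxy)benzaldehyde
Product: 7 (4S,5S)-5-{2-[2-bromo-4-formyl-6-(methoxymethoxy)phenoxy]propan-2-yl}-2,2-dimethyl-1,3-dioxolane-4-carboxylic acid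
Conditions: 4, NaH (2.2 equiv), THF, 0 °C → rt; then 6 (1.05 equiv), DMF, 0 → 25 °C; 1 M HCl (0 °C) to pH 3–4
Reagents that add atoms: none
Why: Nucleophilic aromatic substitution (addition–elimination) in which the tertiary alkoxide of the dianion displaces fluoride para to the formyl group with inductive help from the ortho bromine, the carboxylate being far less nucleophilic; no stereocentre is involved.

Step 5
Reactants: 7 (4S,5S)-5-{2-[2-bromo-4-formyl-6-(methoxymethoxy)phenoxy]propan-2-yl}-2,2-dimethyl-1,3-dioxolane-4-carboxylic acid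
Product: 8 (3aS,9bS)-6-(methoxymethoxy)-2,2,4,4-tetramethyl-3a,9b-dihydro-4H-[1,3]dioxolo[4,5-c]chromene-8-carbaldehyde
Conditions: Ir[dF(CF3)ppy]2(dtbbpy)PF6 (2 mol %), NiCl2·glyme (10 mol %), 4,4'-di-tert-butyl-2,2'-bipyridine (15 mol %), Cs2CO3 (1.5 equiv), degassed DMF (0.01 M), 450 nm LEDs, 25 °C
Reagents that add atoms: none
Why: Proposed new method: a ring-closing, stereo-rewriting decarboxylative arylation in which the excited trivalent iridium photocatalyst oxidises the caesium carboxylate of 7, loss of CO2 gives the planar C4 dioxolanyl (alpha-oxy) radical and erases the tartrate C4 centre, the tethered aryl bromide adds to low-valent nickel, reversible radical capture gives a seven-membered trivalent nickel alkyl–aryl species and reductive elimination forms C4–C4a; because the C3–C4 bond is locked in the dioxolane only the cis-fused chroman can close without severe strain, so the bought (S)-C3 centre dictates (S)-C4; the closest known reaction type is the intermolecular nickel/photoredox decarboxylative arylation of alpha-oxy acids with aryl bromides, which has not been shown as a ring closure or for neighbour-controlled re-setting of a carbinol centre.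

Step 6
Reactants: 8 (3aS,9bS)-6-(methoxymethoxy)-2,2,4,4-tetramethyl-3a,9b-dihydro-4H-[1,3]dioxolo[4,5-c]chromene-8-carbaldehyde; 9 1-(2,4-dihydroxyphenyl)ethanone
Product: 11 (E)-1-(2,4-dihydroxyphenyl)-3-[(3aS,9bS)-6-(methoxymethoxy)-2,2,4,4-tetramethyl-3a,9b-dihydro-4H-[1,3]dioxolo[4,5-c]chromen-8-yl]prop-2-en-1-one, via aldol adduct 10 (not isolated)
Conditions: 9 (1.2 equiv), KOH (50% aq., 10 equiv), EtOH, 25 °C, 36 h; then AcOH to pH 6
Reagents that add atoms: none
Why: Claisen–Schmidt aldol condensation of a non-enolisable aldehyde with the unprotected dihydroxyacetophenone (standard for 2',4'-dihydroxychalcones), E1cB dehydration giving the thermodynamic E enone; the acetonide, MOM ether and both stereocentres are base-stable.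

Step 7
Reactants: 11 (E)-1-(2,4-dihydroxyphenyl)-3-[(3aS,9bS)-6-(methoxymethoxy)-2,2,4,4-tetramethyl-3a,9b-dihydro-4H-[1,3]dioxolo[4,5-c]chromen-8-yl]prop-2-en-1-one
Product: 12 (E)-1-(2,4-dihydroxyphenyl)-3-[(3S,4S)-3,4,8-trihydroxy-2,2-dimethyl-3,4-dihydro-2H-chromen-6-yl]prop-2-en-1-one
Conditions: 2 M aq. HCl/THF (1:2), 40 °C, 6–10 h
Reagents that add atoms: none
Why: Acid-catalysed acetal hydrolysis removes the acetonide and the MOM ether together through oxocarbenium ions at the acetal carbons, so the C3–O and C4–O bonds are never broken and the (3S,4S) cis-diol is retained.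

## Compound list

1 | dimethyl (4S,5S)-2,2-dimethyl-1,3-dioxolane-4,5-dicarboxylate (dimethyl 2,3-O-isopropylidene-D-tartrate) | COC(=O)[C@H]1OC(C)(C)O[C@@H]1C(=O)OC | starting material
2 | (4S,5S)-5-(methoxycarbonyl)-2,2-dimethyl-1,3-dioxolane-4-carboxylic acid | OC(=O)[C@H]1OC(C)(C)O[C@@H]1C(=O)OC | intermediate
3 | (4S,5S)-5-acetyl-2,2-dimethyl-1,3-dioxolane-4-carboxylic acid, present as its magnesium carboxylate | OC(=O)[C@H]1OC(C)(C)O[C@@H]1C(C)=O | intermediate (not isolated)
4 | (4S,5S)-5-(2-hydroxypropan-2-yl)-2,2-dimethyl-1,3-dioxolane-4-carboxylic acid | OC(=O)[C@H]1OC(C)(C)O[C@@H]1C(C)(C)O | intermediate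
5 | 3-bromo-4-fluoro-5-hydroxybenzaldehyde | O=Cc1cc(O)c(F)c(Br)c1 | starting material
6 | 3-bromo-4-fluoro-5-(methoxymethoxy)benzaldehyde | COCOc1cc(C=O)cc(Br)c1F | intermediate
7 | (4S,5S)-5-{2-[2-bromo-4-formyl-6-(methoxymethoxy)phenoxy]propan-2-yl}-2,2-dimethyl-1,3-dioxolane-4-carboxylic acid | OC(=O)[C@H]1OC(C)(C)O[C@@H]1C(C)(C)Oc2c(Br)cc(C=O)cc2OCOC | intermediate
8 | (3aS,9bS)-6-(methoxymethoxy)-2,2,4,4-tetramethyl-3a,9b-dihydro-4H-[1,3]dioxolo[4,5-c]chromene-8-carbaldehyde (cis-fused acetonide of the (3S,4S)-chroman-3,4-diol, 8-O-MOM, 6-CHO) | CC1(C)Oc2c(OCOC)cc(C=O)cc2[C@@H]3OC(C)(C)O[C@H]13 | intermediate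
9 | 1-(2,4-dihydroxyphenyl)ethanone (2,4-dihydroxyacetophenone) | CC(=O)c1ccc(O)cc1O | starting material
10 | 1-(2,4-dihydroxyphenyl)-3-hydroxy-3-[(3aS,9bS)-6-(methoxymethoxy)-2,2,4,4-tetramethyl-3a,9b-dihydro-4H-[1,3]dioxolo[4,5-c]chromen-8-yl]propan-1-one, both epimers at the new carbinol | CC1(C)Oc2c(OCOC)cc(C(O)CC(=O)c4ccc(O)cc4O)cc2[C@@H]3OC(C)(C)O[C@H]13 | intermediate (not isolated)
11 | (E)-1-(2,4-dihydroxyphenyl)-3-[(3aS,9bS)-6-(methoxymethoxy)-2,2,4,4-tetramethyl-3a,9b-dihydro-4H-[1,3]dioxolo[4,5-c]chromen-8-yl]prop-2-en-1-one | CC1(C)Oc2c(OCOC)cc(/C=C/C(=O)c4ccc(O)cc4O)cc2[C@@H]3OC(C)(C)O[C@H]13 | intermediate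
12 | (E)-1-(2,4-dihydroxyphenyl)-3-[(3S,4S)-3,4,8-trihydroxy-2,2-dimethyl-3,4-dihydro-2H-chromen-6-yl]prop-2-en-1-one | CC1(C)Oc2c(O)cc(/C=C/C(=O)c3ccc(O)cc3O)cc2[C@H](O)[C@@H]1O | target

## Step count and risks

Total steps: 7. Longest linear sequence: 6 (1 → 2 → 4 → 7 → 8 → 11 → 12); step 3 is a one-step side branch.

Most likely to fail:

1. Step 5 (the proposed new ring closure). Risks are protodecarboxylation, oligomerisation instead of closure, radical ipso attack on the aryl ether, and an unproven cis:trans ratio at C4. Fallback with known chemistry, setting out from 7 and coming back at 8: 7 is esterified with N-hydroxyphthalimide (DIC, cat. DMAP, CH2Cl2, rt) to its N-hydroxyphthalimide ester F1. F1 is then closed without light by the established nickel-catalysed reductive decarboxylative arylation of such redox-active esters with aryl halides (NiBr2·glyme, 4,4'-di-tert-butyl-2,2'-bipyridine, Zn dust, DMA, 0.01 M, 25–40 °C). Single-electron reduction of the phthalimide ester gives the same C4 radical, so the cis-fusion argument still sets C4 and the product is 8.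

2. Step 4 (SNAr of a hindered tertiary alkoxide next to a free formyl group). Risks are slow substitution at a carbon flanked by Br and OMOM, and alkoxide addition or hydride transfer at the aldehyde. Fallback, setting out from 6 and 4 and coming back at 8: the formyl group is carried as a nitrile. 6 is converted with I2/aq. NH3 (THF, rt) into 3-bromo-4-fluoro-5-(methoxymethoxy)benzonitrile F2. SNAr of the dianion of 4 on F2 (cyano activates like formyl but cannot add alkoxide, so the mixture can be warmed to 60–80 °C) gives (4S,5S)-5-{2-[2-bromo-4-cyano-6-(methoxymethoxy)phenoxy]propan-2-yl}-2,2-dimethyl-1,3-dioxolane-4-carboxylic acid F3. The ring closure under the step-5 conditions gives the tricyclic nitrile (3aS,9bS)-6-(methoxymethoxy)-2,2,4,4-tetramethyl-3a,9b-dihydro-4H-[1,3]dioxolo[4,5-c]chromene-8-carbonitrile F4. Reduction with i-Bu2AlH (toluene, −78 °C) and aqueous work-up gives 8.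

3. Step 7 (acid unmasking of the finished chalcone). Risks are ionisation at benzylic C4 (epimerisation to the trans-diol) and acid-promoted closure of the 2'-hydroxychalcone to a flavanone. Fallback, setting out from 8 and coming back at 12: deprotect before the condensation. 8 is hydrolysed (2 M aq. HCl/THF, 40 °C) to (3S,4S)-3,4,8-trihydroxy-2,2-dimethyl-3,4-dihydro-2H-chromene-6-carbaldehyde F5; here the formyl group para to O1 makes C4 ionisation least likely and no chalcone is present. F5 and 9 are then condensed with KOH in EtOH/H2O (rt, AcOH quench to pH 5), through the β-hydroxy ketone 1-(2,4-dihydroxyphenyl)-3-hydroxy-3-[(3S,4S)-3,4,8-trihydroxy-2,2-dimethyl-3,4-dihydro-2H-chromen-6-yl]propan-1-one F6, to give 12 directly, so the cis-diol chalcone never meets strong acid.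

## Further compounds

F1 | step 5 | 1,3-dioxoisoindolin-2-yl (4S,5S)-5-{2-[2-bromo-4-formyl-6-(methoxymethoxy)phenoxy]propan-2-yl}-2,2-dimethyl-1,3-dioxolane-4-carboxylate | O=C(ON1C(=O)c2ccccc2C1=O)[C@H]3OC(C)(C)O[C@@H]3C(C)(C)Oc4c(Br)cc(C=O)cc4OCOC
F2 | step 4 | 3-bromo-4-fluoro-5-(methoxymethoxy)benzonitrile | COCOc1cc(C#N)cc(Br)c1F
F3 | step 4 | (4S,5S)-5-{2-[2-bromo-4-cyano-6-(methoxymethoxy)phenoxy]propan-2-yl}-2,2-dimethyl-1,3-dioxolane-4-carboxylic acid | OC(=O)[C@H]1OC(C)(C)O[C@@H]1C(C)(C)Oc2c(Br)cc(C#N)cc2OCOC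
F4 | step 4 | (3aS,9bS)-6-(methoxymethoxy)-2,2,4,4-tetramethyl-3a,9b-dihydro-4H-[1,3]dioxolo[4,5-c]chromene-8-carbonitrile | CC1(C)Oc2c(OCOC)cc(C#N)cc2[C@@H]3OC(C)(C)O[C@H]13
F5 | step 7 | (3S,4S)-3,4,8-trihydroxy-2,2-dimethyl-3,4-dihydro-2H-chromene-6-carbaldehyde | CC1(C)Oc2c(O)cc(C=O)cc2[C@H](O)[C@@H]1O
F6 | step 7 | 1-(2,4-dihydroxyphenyl)-3-hydroxy-3-[(3S,4S)-3,4,8-trihydroxy-2,2-dimethyl-3,4-dihydro-2H-chromen-6-yl]propan-1-one | CC1(C)Oc2c(O)cc(C(O)CC(=O)c3ccc(O)cc3O)cc2[C@H](O)[C@@H]1O
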